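Slowness is the danger in this flask. An excess of 80 % needs the left-handed substrate down to 0.111 of the right-handed one, 0.954 of a tenfold fall, within 40 min.

common to all: precatalyst 8.5 mM

| flask | left-handed substrate | right-handed substrate | coupling partner | remark | time |
|---|---|---|---|---|---|
| beta | 0.24 M | 0.24 M | 0.51 M | run made earlier |  |
| epsilon | 0.37 M | 0.37 M | 0.51 M | run made earlier |  |
| gamma | 0.17 M | 0.17 M | 0.26 M | run made earlier |  |
| flask | 0.17 M | 0.17 M | 0.510 M |  | 40 min |

| run | time / min | right-handed substrate / % | left-handed substrate / % |
|---|---|---|---|
| beta | 10.0 | 44 | 16 |
| beta | 20.0 | 47 | 0 |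
| beta | 30.0 | 46 | 0 |
| beta | 40.0 | 40 | 0 |
| epsilon | 5.00 | 50 | 37 |
| epsilon | 15.0 | 48 | 9 |
| epsilon | 25.0 | 46 | 1 |
| epsilon | 40.0 | 43 | 0 |
| gamma | 10.0 | 49 | 30 |
| gamma | 20.0 | 45 | 9 |
| gamma | 30.0 | 47 | 2 |
| gamma | 40.0 | 43 | 1 |

(each reading ± 2 percentage points)

- free catalyst is single-handed; left-handed substrate and right-handed substrate are mirror images of each other, charged as a racemate, each of them at the stated concentration
- what may be going on: free catalyst + left-handed substrate <-> catalyst intermediate A; free catalyst + right-handed substrate <-> catalyst intermediate B; coupling partner + catalyst intermediate A -> free catalyst + left-handed product; coupling partner + catalyst intermediate B -> free catalyst + right-handed product; coupling partner + precatalyst -> free catalyst + spent reagent; free catalyst <-> dormant form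

1. whether the excess of right-handed substrate over left-handed substrate among what is left of the two reaches 80 % by 40 min (no / yes)
2. the highest excess of right-handed substrate over left-handed substrate among what is left of the two up to 40 min

This reckoning follows rates. In the gamma run the left-handed substrate falls from 30 % to 2 % between 10.0 min and 30.0 min, a pseudo-first-order pace of 0.135 /min. This is a rough reading: its last point is 2 %, with a scatter of 2 percentage points. The coupling partner at 20.0 min, charge minus what has reacted, is 0.104 M, so the pace per molar partner is 1.31 /M/min.

At its full 0.510 M of partner, this reckoning gives this flask an open pace of 0.667 /min. The start runs below that. The beta run, with the same partner and precatalyst, loses 0.0163 M/min, which on this flask's 0.17 M is 0.0960 /min, a factor of 6.95 down. At that loss the charge lasts 10.4 min, less than 40 min.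

Late, counting the left-handed charge as reacted and the right-handed one as untouched, this reckoning puts the partner lower by a factor of 1.50. That leaves a pace of 0.444 /min and 5.18 min for each tenfold fall, the decade time. The remaining time holds 5.71 decade times, more than the excess asks.

The forecast says yes, with a top of 99.8 %, on the ground that “The rate therefore rises with partner”. Its late decay of 0.2 to 0.3 per minute differs from the 0.444 /min of this reckoning.

The flask gives yes and a top of >99.9 %.

    free catalyst + left-handed substrate ⇌ catalyst intermediate A (K = 27.0 /M, k = 8.07 /M/s)
    free catalyst + right-handed substrate ⇌ catalyst intermediate B (K = 3.20 /M, k = 19.9 /M/s)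
    coupling partner + catalyst intermediate A → free catalyst + left-handed product (k = 0.223 /M/s)
    coupling partner + catalyst intermediate B → free catalyst + right-handed product (k = 0.0245 /M/s)
    coupling partner + precatalyst → free catalyst + spent reagent (k = 0.0110 /M/s)
    free catalyst ⇌ dormant form (K = 0.860, k = 0.00146 /s)

The excess in this flask passes 80 % at 10.6 min, with 47.6 % of right-handed substrate left. Between 4.00 min and 20.0 min the left-handed substrate in this flask falls from 31.6 % to 0.201 %, at 7.28 min per tenfold fall against the decade time of 5.18 min. In the epsilon run the mean partner between 15.0 min and 25.0 min is 0.155 M, so the same constant gives a decade time of 11.3 min. The epsilon readings, 9 % falling to 1 %, give 10.5 min.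

(The readings come from a simulation with made-up constants; noise was put on by code.)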